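**Retrosynthetic overview**
- The cinnamate comes from Heck arylation of the 6-O-acrylate of eudesmane-4β,6β-diol with 3-iodophenol.
- The diol comes from trans-diaxial Markovnikov hydration of eudesm-3-en-6β-ol (sets C4), itself from deconjugative protonation and hydride reduction of eudesm-4-en-6-one (sets C5 and C6).
- The decalin comes from an intramolecular diene–ynone [4+2] of an acyclic precursor: ring B (C5–C10) and ring A (C3–C4) close in the same operation, and C10 is the only stereocentre formed.
- The acyclic diene–yne comes from propynyl addition and allylidene Wittig olefination of (S)-2-isopropyl-5-oxohexanal, made by organocatalytic Michael addition of isovaleraldehyde to methyl vinyl ketone (sets C7).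

Numbering: eudesmane numbering is used (C4 carbinol, C5 ring-fusion CH, C6 ester carbon, C7 isopropyl carbon, C10 methyl-bearing ring-fusion carbon; ring A = C1–C5 and C10, ring B = C5–C10); β means the face of the C10 methyl.

Assumption: the (S)-diarylprolinol ether in step 1 gives the (S)-aldehyde (electrophile enters anti to the diarylmethyl group); if the sense is opposite, the enantiomeric catalyst is used.

**Step 1**
Reactants: 1 3-methylbutanal; 2 but-3-en-2-one
Product: 3 (2S)-5-oxo-2-(propan-2-yl)hexanal
Conditions: (S)-α,α-diphenylprolinol methyl ether (5 mol%), ethyl 3,4-dihydroxybenzoate (20 mol%), neat, 4 °C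
Reagents that add atoms: none
Why: Enamine-catalysed asymmetric Michael addition, in which the diarylmethyl group shields one enamine face so that C7 is formed as S (about 90% ee, to be raised by recrystallising diol 12).

**Step 2**
Reactants: 3 (2S)-5-oxo-2-(propan-2-yl)hexanal
Product: 4 (5S)-6-hydroxy-5-(propan-2-yl)non-7-yn-2-one (C6 epimer mixture)
Conditions: CH3C≡CMgBr (1.05 equiv), THF, −78 °C; aq NH4Cl
Reagents that add atoms: 1-propynylmagnesium bromide, CC#C[Mg]Br
Why: Chemoselective Grignard 1,2-addition to the aldehyde, which is far more electrophilic than the methyl ketone at −78 °C; the new carbinol centre is left as a mixture because step 4 oxidises it away.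

**Step 3**
Reactants: 4 (5S)-6-hydroxy-5-(propan-2-yl)non-7-yn-2-one
Product: 5 (7S)-4-methyl-7-(propan-2-yl)undeca-1,3-dien-9-yn-8-ol (3E/3Z and C8 epimer mixture)
Conditions: CH2=CHCH2PPh3Br (2.5 equiv), n-BuLi (2.5 equiv), THF, −78 → 0 °C; then 4, 0 °C → rt
Reagents that add atoms: allyltriphenylphosphonium bromide, C=CC[P+](c1ccccc1)(c1ccccc1)c1ccccc1.[Br-]
Why: Wittig olefination of the methyl ketone with the allylidene ylide builds the 1,3-diene whose terminus is the future C10; no stereocentre is formed and both alkene isomers lead to the same cycloadduct constitution.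

**Step 4**
Reactants: 5 (7S)-4-methyl-7-(propan-2-yl)undeca-1,3-dien-9-yn-8-ol
Product: 7 (7S,10S)-eudesma-1,4-dien-6-one, via ynone 6 (not isolated)
Conditions: Dess–Martin periodinane, CH2Cl2, 0 °C → rt; then toluene, BHT, 110 °C
Reagents that add atoms: none
Why: Oxidation to the ynone triggers an intramolecular Diels–Alder reaction that closes ring B (C5–C10) and ring A (C3–C4) together; because the dienophile is an alkyne, C10 is the only new stereocentre, set cis to the pseudo-equatorial C7 isopropyl group through a chair-like four-atom tether, and the minor C10 epimer is removed by chromatography before any base is used.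

**Step 5**
Reactants: 7 (7S,10S)-eudesma-1,4-dien-6-one
Product: 8 (7S,10R)-eudesm-4-en-6-one
Conditions: H2 (3 atm), RhCl(PPh3)3 (5 mol%), benzene/EtOH, rt
Reagents that add atoms: none
Why: Homogeneous catalytic hydrogenation saturates only the cis-disubstituted C1=C2 bond and leaves the tetrasubstituted conjugated C4=C5 bond; no stereocentre is formed (the C10 descriptor changes by priority only).

**Step 6**
Reactants: 8 (7S,10R)-eudesm-4-en-6-one
Product: 10 (5R,6R,7S,10R)-eudesm-3-en-6-ol, via eudesm-3-en-6-one 9 (not isolated)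
Conditions: KOt-Bu, t-BuOH, rt; 10% aq AcOH, 0 °C; then crude in MeOH, NaBH4, −20 → 0 °C
Reagents that add atoms: none
Why: Deconjugative isomerisation through the extended dienolate (as in isophorone to β-isophorone) with kinetic α-protonation at C5 on the face opposite the angular methyl gives the trans ring fusion (5α-H), and immediate borohydride reduction from the same unhindered α face gives the axial 6β-alcohol before reconjugation can occur.

**Step 7**
Reactants: 10 (5R,6R,7S,10R)-eudesm-3-en-6-ol
Product: 12 (4S,5S,6R,7S,10R)-eudesmane-4,6-diol, via organomercury acetate 11 (not isolated)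
Conditions: Hg(OAc)2, THF/H2O, rt; then NaBH4, aq NaOH, 0 °C
Reagents that add atoms: water, O
Why: Oxymercuration–demercuration (Markovnikov hydration), in which the mercurinium ion forms on the open α face and water opens it at the tertiary C4 in the trans-diaxial (Fürst–Plattner) sense, giving the axial 4β-hydroxyl and equatorial 4α-methyl before NaBH4 replaces mercury by hydrogen.

**Step 8**
Reactants: 12 (4S,5S,6R,7S,10R)-eudesmane-4,6-diol
Product: 13 (4S,5S,6R,7S,10R)-4-hydroxyeudesman-6-yl prop-2-enoate
Conditions: CH2=CHCOCl, Et3N, DMAP (cat.), BHT, CH2Cl2, 0 °C → rt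
Reagents that add atoms: acryloyl chloride, C=CC(=O)Cl
Why: DMAP-catalysed acylation of the secondary 6β-hydroxyl with the small acryloyl group while the tertiary 4β-hydroxyl stays free; no stereocentre is touched.

**Step 9**
Reactants: 13 (4S,5S,6R,7S,10R)-4-hydroxyeudesman-6-yl prop-2-enoate; 14 3-iodophenol
Product: 15 (4S,5S,6R,7S,10R)-4-hydroxyeudesman-6-yl (2E)-3-(3-hydroxyphenyl)prop-2-enoate
Conditions: Pd(OAc)2 (5 mol%), P(o-tol)3, Et3N, DMF, 90 °C
Reagents that add atoms: none
Why: Mizoroki–Heck arylation of the acrylate gives the (E)-cinnamate by syn insertion and syn β-hydride elimination, and it tolerates the free phenol and the tertiary alcohol.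

**Compound list**
1 | 3-methylbutanal (isovaleraldehyde) | CC(C)CC=O | starting material
2 | but-3-en-2-one (methyl vinyl ketone) | CC(=O)C=C | starting material
3 | (2S)-5-oxo-2-(propan-2-yl)hexanal | CC(C)[C@@H](C=O)CCC(C)=O | intermediate
4 | (5S)-6-hydroxy-5-(propan-2-yl)non-7-yn-2-one, C6 epimers | CC#CC(O)[C@H](C(C)C)CCC(C)=O | intermediate
5 | (7S)-4-methyl-7-(propan-2-yl)undeca-1,3-dien-9-yn-8-ol, 3E/3Z and C8 epimers | CC#CC(O)[C@H](C(C)C)CCC(C)=CC=C | intermediate
6 | (7S)-4-methyl-7-(propan-2-yl)undeca-1,3-dien-9-yn-8-one | CC#CC(=O)[C@H](C(C)C)CCC(C)=CC=C | intermediate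
7 | (7S,10S)-eudesma-1,4-dien-6-one = (2S,4aS)-4a,8-dimethyl-2-(propan-2-yl)-3,4,4a,7-tetrahydronaphthalen-1(2H)-one | CC1=C2C(=O)[C@H](C(C)C)CC[C@@]2(C)C=CC1 | intermediate
8 | (7S,10R)-eudesm-4-en-6-one = (2S,4aR)-4a,8-dimethyl-2-(propan-2-yl)-3,4,4a,5,6,7-hexahydronaphthalen-1(2H)-one | CC1=C2C(=O)[C@H](C(C)C)CC[C@@]2(C)CCC1 | intermediate
9 | (5R,7S,10R)-eudesm-3-en-6-one (trans-fused, 5α-H) | CC(C)[C@@H]1CC[C@@]2(C)CCC=C(C)[C@@H]2C1=O | intermediate
10 | (5R,6R,7S,10R)-eudesm-3-en-6-ol (6β-OH, axial) | CC(C)[C@@H]1CC[C@@]2(C)CCC=C(C)[C@@H]2[C@@H]1O | intermediate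
11 | 3α-(acetoxymercurio)eudesmane-4β,6β-diol | CC(C)[C@@H]1CC[C@@]2(C)CC[C@@H]([Hg]OC(C)=O)[C@](C)(O)[C@@H]2[C@@H]1O | intermediate
12 | (4S,5S,6R,7S,10R)-eudesmane-4,6-diol (4β,6β) | CC(C)[C@@H]1CC[C@@]2(C)CCC[C@](C)(O)[C@@H]2[C@@H]1O | intermediate
13 | (4S,5S,6R,7S,10R)-4-hydroxyeudesman-6-yl prop-2-enoate | CC(C)[C@@H]1CC[C@@]2(C)CCC[C@](C)(O)[C@@H]2[C@@H]1OC(=O)C=C | intermediate
14 | 3-iodophenol | Oc1cccc(I)c1 | starting material
15 | (4S,5S,6R,7S,10R)-4-hydroxyeudesman-6-yl (2E)-3-(3-hydroxyphenyl)prop-2-enoate | CC(C)[C@@H]1CC[C@@]2(C)CCC[C@](C)(O)[C@@H]2[C@@H]1OC(=O)/C=C/c1cccc(O)c1 | target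

**Totals**
Total step count: 9. Longest linear sequence: 9 steps (from 1 and 2).

**Steps most likely to fail**

Step 4. The diene terminus that becomes C10 always carries a cis substituent, so the reactive s-cis conformer is strained and the cycloaddition may be slow. Facial control by C7 through the tether may be modest, and the α-centre of ynone 6 could epimerise on prolonged heating. The fallback sets out from 5. Zerovalent-nickel-catalysed [4+2] cycloisomerisation of the unactivated dienyne (Ni(cod)2, tris(2-biphenylyl) phosphite, THF, rt) runs through a nickelacycle at the alcohol oxidation level instead of a thermal pericyclic transition state and gives (7S,10S)-eudesma-1,4-dien-6-ol F1 as C6 epimers. Dess–Martin oxidation of F1 then returns to 7.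

Step 6. The dienolate may be reprotonated at C3 (giving back 8) or at C5 from the β face (cis fusion), some exocyclic dienolate may form, and 9 may reconjugate before it is reduced.

Step 7. Axial attack of water at C4 is syn to both the C10 methyl and the 6β-hydroxyl, so the hydration may be slow or give mixtures, and the 6β-hydroxyl may interfere. The fallback sets out from 10. Epoxidation directed by the homoallylic 6β-hydroxyl (VO(acac)2, t-BuOOH) delivers oxygen to the β face and gives 3β,4β-epoxyeudesman-6β-ol F2. LiAlH4 then opens the epoxide at the secondary C3 in the trans-diaxial sense and comes back to the route at 12.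

**Further compounds**
F1 | step 4 | (7S,10S)-eudesma-1,4-dien-6-ol, C6 epimers | CC1=C2C(O)[C@H](C(C)C)CC[C@@]2(C)C=CC1
F2 | step 7 | 3β,4β-epoxyeudesman-6β-ol | CC(C)[C@@H]1CC[C@@]2(C)CC[C@@H]3O[C@]3(C)[C@@H]2[C@@H]1O
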